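**Retrosynthetic overview** (drimane numbering: ring A = C1–C5 and C10, ring B = C5–C10, C11 = the CH2O carbon)
1. Late bonds: C9–H by acid-mediated shift of a C8=C9 alkene into conjugation with C6=O; C11–O by Mitsunobu etherification with umbelliferone; C9–C11 by Stille hydroxymethylation of a C9 enol triflate.
2. The enol triflate comes from a trans-fused 7-ene-3,6,9-trione by conjugate hydride delivery to C7 and O-sulfonylation of the resulting C9 enolate.
3. Key disconnection: C4–C5 and C1–C10. Ring A is grafted onto one alkene of a cyclohexadienone by a catalytic enantioselective Diels–Alder reaction with the 2-silyloxydiene C1=C2–C3(OSi)=C4Me2.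
4. Feature used: ring B carries oxygen on C6 and C9 (1,4 across the ring) and methyl groups on C8 and C10, the two carbons flanking C9. That is the pattern of 2,6-dimethyl-1,4-benzoquinone, and its C6 monoketal has a mirror plane through C6 and C9, so C5=C10 and C7=C8 are equivalent.
5. Ring order: ring B is bought as an arene and dearomatised, ring A is closed in the key step, the coumarin is attached near the end.

Key step: step 3

Assumption: the (R)-BINOL titanium complex is taken to select the dienone face that leads to the (10R) adduct drawn; if the sense proves opposite, (S)-BINOL is used and nothing else changes.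

**Step 1**
Reactants: 1 4-methoxy-2,6-dimethylphenol
Product: 2 4,4-dimethoxy-2,6-dimethylcyclohexa-2,5-dien-1-one
Conditions: PhI(OAc)2 (1.1 equiv), MeOH, 0 °C
Reagents that add atoms: methanol, CO
Why: Oxidative dearomatisation of a para-methoxyphenol with PhI(OAc)2 in methanol traps the phenoxonium ion at the methoxy-bearing carbon as the dimethyl ketal (quinone monoketal formation), and no stereocentre is formed.

**Step 2**
Reactants: 3 4-methylpent-1-en-3-one
Product: 4 3-(tert-butyldimethylsilyloxy)-4-methylpenta-1,3-diene
Conditions: TBSOTf, Et3N, Et2O, 0 → 23 °C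
Reagents that add atoms: tert-butyldimethylsilyl trifluoromethanesulfonate, CC(C)(C)[Si](C)(C)OS(=O)(=O)C(F)(F)F
Why: Soft enolisation (silyl triflate and amine) of the vinyl ketone can only remove the isopropyl methine proton, so O-silylation gives the 2-silyloxydiene with the fully substituted enol silane terminus, and no stereocentre is formed.

**Step 3**
Reactants: 2 4,4-dimethoxy-2,6-dimethylcyclohexa-2,5-dien-1-one; 4 3-(tert-butyldimethylsilyloxy)-4-methylpenta-1,3-diene
Product: 7 trans-fused (5R,10R)-11-nordrim-7-ene-3,6,9-trione, via cis-fused silyl enol ether ketal adduct 5 (not isolated), via cis-fused ene-trione 6 (not isolated)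
Conditions: TiCl2(O-i-Pr)2 (20 mol %), (R)-BINOL (20 mol %), 4 Å MS, CH2Cl2, −30 → 0 °C, 4 in excess; then 1 M HCl, THF, 23 °C
Reagents that add atoms: water, O
Why: The chiral titanium–BINOL complex binds the single carbonyl C9=O of 2, and the nucleophilic, fully substituted enol silane terminus C4 of 4 bonds to the β carbon C5 while the vinyl terminus C1 bonds to the α carbon C10, either as a strongly asynchronous [4+2] or as a Mukaiyama–Michael addition followed by Michael closure of the titanium enolate onto the silyloxyallyl cation. The closest known reactions are the titanium–BINOL-catalysed enantioselective Diels–Alder reaction of 1,4-quinone monoketals with 2-silyloxydienes and the Lewis-acid double-Michael annulation of terminally dimethylated 2-silyloxydienes with 2-methylcycloalkenones. Ring A is the only ring closed, as the six-membered ring of the formal [4+2]; in the stepwise picture the second bond forms by 6-endo-trig attack of the C10 enolate carbon on C1. C10 is set by the catalyst, which decides the dienone face that the diene approaches; since 2 has mirror planes through C6/C9 and in the ring plane, choosing between the enantiotopic faces of the reacting alkene is the only decision, and endo or exo approach creates no further stereocentre. C5 is first formed cis to the C10 methyl (suprafacial addition) and is then equilibrated to the trans fusion by acid-catalysed enolisation toward C6 once the ketal is hydrolysed, the same acid cleaving the C3 silyl enol ether. The step needs regiocontrol, secured by the enol silane polarity (the other orientation would join the two fully substituted carbons C4 and C10), and mono-addition, secured because the remaining enone is flanked by the new quaternary C10, which also blocks aromatisation.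

**Step 4**
Reactants: 7 trans-fused (5R,10R)-11-nordrim-7-ene-3,6,9-trione
Product: 9 (5S,10R)-3,6-dioxo-11-nordrim-8-en-9-yl trifluoromethanesulfonate, via lithium C9 enolate 8 (not isolated)
Conditions: LiBH(s-Bu)3 (1.0 equiv), THF, −78 °C; then N-(5-chloropyridin-2-yl)triflimide, −78 → 0 °C; NH4Cl quench
Reagents that add atoms: N-(5-chloropyridin-2-yl)-1,1,1-trifluoro-N-(trifluoromethylsulfonyl)methanesulfonamide, O=S(=O)(N(c1ccc(Cl)cn1)S(=O)(=O)C(F)(F)F)C(F)(F)F
Why: Conjugate reduction of the doubly activated ene-1,4-dione by the bulky borohydride puts hydride on the unsubstituted C7 (β to C9=O) and gives the C9 enolate regiospecifically, which is O-sulfonylated in the same flask (reductive enol triflate formation); C8 becomes sp2, no stereocentre is created, and C5 and C10 are untouched.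

**Step 5**
Reactants: 9 (5S,10R)-3,6-dioxo-11-nordrim-8-en-9-yl trifluoromethanesulfonate; 10 (tributylstannyl)methanol
Product: 11 (5S,10R)-11-hydroxydrim-8-ene-3,6-dione
Conditions: Pd(PPh3)4 (10 mol %), LiCl (3 equiv), 1,4-dioxane, 90 °C
Reagents that add atoms: none
Why: Stille coupling (Migita–Kosugi–Stille hydroxymethylation) of the enol triflate with the α-hydroxymethylstannane, which transfers CH2OH in preference to butyl, forms C9–C11 under neutral conditions that leave the base-sensitive β,γ-unsaturated ketone alone, and no stereocentre is formed.

**Step 6**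
Reactants: 11 (5S,10R)-11-hydroxydrim-8-ene-3,6-dione; 12 umbelliferone (7-hydroxy-2H-chromen-2-one)
Product: 13 (5S,10R)-11-[(2-oxo-2H-chromen-7-yl)oxy]drim-8-ene-3,6-dione
Conditions: PPh3, DIAD, THF, 0 → 23 °C
Reagents that add atoms: none
Why: Mitsunobu etherification of the primary allylic alcohol with the acidic phenol forms C11–O by SN2 displacement at CH2 under essentially neutral conditions, and no stereocentre is involved.

**Step 7**
Reactants: 13 (5S,10R)-11-[(2-oxo-2H-chromen-7-yl)oxy]drim-8-ene-3,6-dione
Product: 14 epi-conferdione, (5S,9R,10S)-11-[(2-oxo-2H-chromen-7-yl)oxy]drim-7-ene-3,6-dione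
Conditions: p-TsOH·H2O (5 mol %), CH2Cl2, 0 → 23 °C, short reaction time
Reagents that add atoms: none
Why: Acid-catalysed enolisation of the C6 ketone toward C7 gives the 6,8-dienol, whose γ-protonation at C9 moves the alkene into conjugation (β,γ- to α,β-enone isomerisation); the proton is expected to arrive axially on the face of C9 opposite the axial C10 methyl, which places H-9 cis to H-5 and C11 equatorial as in the target, and acid is used because under base the product could lose umbelliferone by vinylogous β-elimination.

**Compound list**
1 | 4-methoxy-2,6-dimethylphenol | COc1cc(C)c(O)c(C)c1 | starting material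
2 | 4,4-dimethoxy-2,6-dimethylcyclohexa-2,5-dien-1-one | COC1(OC)C=C(C)C(=O)C(C)=C1 | intermediate
3 | 4-methylpent-1-en-3-one | C=CC(=O)C(C)C | starting material
4 | 3-(tert-butyldimethylsilyloxy)-4-methylpenta-1,3-diene | C=CC(O[Si](C)(C)C(C)(C)C)=C(C)C | intermediate
5 | cis-fused adduct, (5S,10R)-3-(tert-butyldimethylsilyloxy)-6,6-dimethoxy-11-nordrima-2,7-dien-9-one (H-5 and the C10 methyl on the same face) | CC1=CC(OC)(OC)[C@H]2C(C)(C)C(O[Si](C)(C)C(C)(C)C)=CC[C@@]2(C)C1=O | intermediate
6 | cis-fused (5S,10R)-11-nordrim-7-ene-3,6,9-trione | CC1=CC(=O)[C@H]2C(C)(C)C(=O)CC[C@@]2(C)C1=O | intermediate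
7 | trans-fused (5R,10R)-11-nordrim-7-ene-3,6,9-trione; ketones at C3, C6, C9, alkene C7=C8, methyls on C4 (two), C8 and C10, H-5 anti to the C10 methyl | CC1=CC(=O)[C@@H]2C(C)(C)C(=O)CC[C@@]2(C)C1=O | intermediate
8 | lithium (5S,10R)-3,6-dioxo-11-nordrim-8-en-9-olate | CC1=C(O[Li])[C@]2(C)CCC(=O)C(C)(C)[C@H]2C(=O)C1 | intermediate
9 | (5S,10R)-3,6-dioxo-11-nordrim-8-en-9-yl trifluoromethanesulfonate (trans-fused, C8=C9) | CC1=C(OS(=O)(=O)C(F)(F)F)[C@]2(C)CCC(=O)C(C)(C)[C@H]2C(=O)C1 | intermediate
10 | (tributylstannyl)methanol | CCCC[Sn](CCCC)(CCCC)CO | starting material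
11 | (5S,10R)-11-hydroxydrim-8-ene-3,6-dione (trans-fused, C8=C9, CH2OH on C9) | CC1=C(CO)[C@]2(C)CCC(=O)C(C)(C)[C@H]2C(=O)C1 | intermediate
12 | umbelliferone (7-hydroxy-2H-chromen-2-one) | Oc1ccc2ccc(=O)oc2c1 | starting material
13 | (5S,10R)-11-[(2-oxo-2H-chromen-7-yl)oxy]drim-8-ene-3,6-dione | CC1=C(COc3ccc4ccc(=O)oc4c3)[C@]2(C)CCC(=O)C(C)(C)[C@H]2C(=O)C1 | intermediate
14 | epi-conferdione, (5S,9R,10S)-11-[(2-oxo-2H-chromen-7-yl)oxy]drim-7-ene-3,6-dione (trans-fused; H-9 cis to H-5, C11 cis to the C10 methyl) | CC1=CC(=O)[C@@H]2C(C)(C)C(=O)CC[C@@]2(C)[C@@H]1COc1ccc2ccc(=O)oc2c1 | target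

**Total step count:** 7
**Longest linear sequence:** 6 steps (steps 1, 3, 4, 5, 6, 7)

**Steps most likely to fail**

Step 3 (key step). A fully substituted enol silane carbon must bond to C5, which sits between the ketal carbon and the methyl-bearing C10. Bond formation may therefore be slow, so that protodesilylation of the diene or Lewis-acid opening of the ketal outruns the annulation, and the catalyst may discriminate the two dienone faces poorly. The fallback replaces catalyst control by a ketal auxiliary and a stoichiometric Lewis acid. It sets out from 2, which is transketalised with (R,R)-hydrobenzoin (PPTS, benzene, reflux, removal of methanol) to the C2-symmetric (R,R)-hydrobenzoin spiroketal F1. In F1 the two alkenes are equivalent and a phenyl group shields one face of each β carbon. F1 is annulated with 4 using the AlBr3/AlMe3 mixed Lewis acid (toluene/CH2Cl2, low temperature), a promoter known to force terminally dimethylated silyloxydienes onto 2-methylcycloalkenones in the stepwise double-Michael mode. This gives the cis-fused silyl enol ether spiroketal adduct F2, which is purified to diastereomeric homogeneity by chromatography or crystallisation. Aqueous HCl in THF then cleaves the silyl enol ether and the ketal and equilibrates C5, and the route is rejoined at 7. If the auxiliary favours the wrong face, (S,S)-hydrobenzoin is used.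

Step 4. Hydride may add to a carbonyl carbon (C3 above all) instead of C7, or the C9 enolate may exchange protons with C7 or C2 before it is sulfonylated, which would give mixtures of enol triflates. The fallback separates reduction from sulfonylation and avoids a free hydride reagent. It sets out from 7, which undergoes rhodium-catalysed 1,4-hydrosilylation (RhCl(PPh3)3 catalytic, Et3SiH, benzene, 50 °C). Saturated ketones are left alone and the product is the C9 triethylsilyl enol ether F3. Fluoride-mediated exchange (CsF, PhNTf2, DME, 23 °C) converts F3 into the enol triflate, and the route is rejoined at 9.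

Step 5. Transfer of the sp3 group from tin to the tetrasubstituted alkenylpalladium species next to the quaternary C10 may be slow, so reduction of the triflate or migration of the alkene on prolonged heating may compete. The fallback forms the C11–O bond before the C9–C11 bond and changes the metal. It sets out from 12 and 9. Umbelliferone 12 is alkylated with potassium (bromomethyl)trifluoroborate (K2CO3, acetone or DMF, 50 °C) to give potassium trifluoro{[(2-oxo-2H-chromen-7-yl)oxy]methyl}borate F4. F4 is joined to 9 by Suzuki–Miyaura coupling (Pd(OAc)2, RuPhos, K3PO4, toluene/H2O, 70–80 °C). The reaction time is kept short because the product can expel the phenoxide under base. The route is rejoined at 13, so 11 and the Mitsunobu step are bypassed.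

**Further compounds**
F1 | step 3 | (2R,3R)-7,9-dimethyl-2,3-diphenyl-1,4-dioxaspiro[4.5]deca-6,9-dien-8-one ((R,R)-hydrobenzoin ketal of 2,6-dimethylbenzoquinone) | CC1=CC2(O[C@H](c3ccccc3)[C@@H](c3ccccc3)O2)C=C(C)C1=O
F2 | step 3 | cis-fused (5S,10R)-3-(tert-butyldimethylsilyloxy)-11-nordrima-2,7-dien-9-one 6-[(R,R)-hydrobenzoin ketal] | CC1=CC2(O[C@H](c3ccccc3)[C@@H](c3ccccc3)O2)[C@H]4C(C)(C)C(O[Si](C)(C)C(C)(C)C)=CC[C@@]4(C)C1=O
F3 | step 4 | (5S,10R)-9-(triethylsilyloxy)-11-nordrim-8-ene-3,6-dione | CC1=C(O[Si](CC)(CC)CC)[C@]2(C)CCC(=O)C(C)(C)[C@H]2C(=O)C1
F4 | step 5 | potassium trifluoro{[(2-oxo-2H-chromen-7-yl)oxy]methyl}borate | [K+].F[B-](F)(F)COc1ccc2ccc(=O)oc2c1
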